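The route rests on ring B (C1–C2(=O)–C3–C4–C5–C10, eremophilane numbering): its ketone lies 1,4 to the quaternary C5, and C4 and C5 carry cis methyl groups. A Lewis acid-promoted Diels–Alder reaction between a 2-silyloxy-1,3-diene (C3=C2–C1=C10, carrying the C9–C8 diol unit from (R)-but-3-ene-1,2-diol) and (E)-2-methylbut-2-enal (C4=C5, formyl carbon C6) closes ring B through the C3–C4 and C5–C10 bonds and sets C4, C5 and C10 in one operation. Ring A is closed later between C7 and C8 by a carbonyl-ene reaction that also creates the isopropenyl group; C9 is finally inverted by oxidation and reduction.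

Key step: step 4

Remark: eremophilane atom labels are kept for every intermediate (ring B = C1, C2, C3, C4, C5, C10; ring A = C5–C10; C11–C13 isopropenyl; C14 methyl on C5; C15 methyl on C4). C9 is carried with the configuration opposite to that of the target until step 13.

Step 1
Reactants: 1 (R)-but-3-ene-1,2-diol
Product: 2 (R)-3,4-bis(triethylsilyloxy)but-1-ene
Conditions: Et3SiCl (2.3 equiv), imidazole, CH2Cl2, 0 °C → rt
Reagents that add atoms: chlorotriethylsilane, CC[Si](CC)(CC)Cl
Why: Silyl ether formation masks both hydroxyl groups without touching the stereocentre that becomes C9.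

Step 2
Reactants: 2 (R)-3,4-bis(triethylsilyloxy)but-1-ene; 3 but-3-en-2-one
Product: 4 (5R,3E)-5,6-bis(triethylsilyloxy)hex-3-en-2-one
Conditions: 3 (3 equiv), second-generation Hoveyda–Grubbs catalyst RuCl2(H2IMes)(=CH-C6H4-2-O-i-Pr) (5 mol%), CH2Cl2, 40 °C
Reagents that add atoms: none
Why: Olefin cross-metathesis of the terminal alkene with the electron-poor enone partner should give the (E)-enone under thermodynamic control, with loss of ethene.

Step 3
Reactants: 4 (5R,3E)-5,6-bis(triethylsilyloxy)hex-3-en-2-one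
Product: 5 (5R,3E)-5,6-bis(triethylsilyloxy)-2-(triisopropylsilyloxy)hexa-1,3-diene
Conditions: i-Pr3SiOTf, Et3N, CH2Cl2, −78 → 0 °C
Reagents that add atoms: triisopropylsilyl trifluoromethanesulfonate, CC(C)[Si](C(C)C)(C(C)C)OS(=O)(=O)C(F)(F)F
Why: Soft enolisation (silyl triflate and amine) of the methyl ketone on its kinetically accessible methyl side should give the cross-conjugated 2-silyloxy-1,3-diene with the (E)-alkene retained.

Step 4
Reactants: 5 (5R,3E)-5,6-bis(triethylsilyloxy)-2-(triisopropylsilyloxy)hexa-1,3-diene; 6 (E)-2-methylbut-2-enal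
Product: 7 (1R,2S,6S)-2-[(1R)-1,2-bis(triethylsilyloxy)ethyl]-1,6-dimethyl-4-(triisopropylsilyloxy)cyclohex-3-ene-1-carbaldehyde (ring B; eremophilane labels 4S,5R,9R,10S)
Conditions: 6 (2 equiv), Me2AlCl (1.2 equiv), CH2Cl2, −78 → −40 °C; Et3N, aq. NaHCO3
Reagents that add atoms: none
Why: The aluminium-complexed enal 6 and the electron-rich diene 5 should react in a concerted, asynchronous normal-demand [4+2] cycloaddition in which bond formation is advanced between the enol-ether terminus C3 and the enal β-carbon C4. The closest known reaction type is the Lewis acid-promoted Diels–Alder reaction of 2-silyloxy-1,3-dienes with α-substituted enals. Ring B is closed as a six-membered ring in the cycloaddition mode, C3–C4 and C5–C10 being formed in the same step. The cis relation of the C4 and C5 methyl groups follows from the (E)-geometry of 6 (suprafacial addition), C10 follows from the endo orientation of the formyl group relative to the (E)-diene terminus (formyl group and side chain cis), and the absolute sense is relayed from the (R)-C9 silyloxy stereocentre, the dienophile approaching anti to the allylic C–O bond with the allylic hydrogen inside. The step needs regio-, endo- and π-facial selectivity: regiochemistry is secured by the matched directing effects of the C2 silyloxy group and the C10 substituent (largest diene coefficient at C3), endo selectivity by carbonyl–Lewis acid activation at low temperature, and facial selectivity by the allylic stereocentre.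

Step 5
Reactants: 7 ring B aldehyde (formyl at C5)
Product: 8 ring B alkyne (ethynyl C6≡C7H at C5 in place of formyl; configuration as in 7)
Conditions: (MeO)2P(O)CHN2, t-BuOK, THF, −78 → 0 °C
Reagents that add atoms: dimethyl (diazomethyl)phosphonate, COP(=O)(OC)C=[N+]=[N-]
Why: Seyferth–Gilbert homologation should turn the non-enolisable formyl group into the terminal alkyne under basic conditions that spare the silyl ethers and the silyl enol ether; no stereocentre is affected.

Step 6
Reactants: 8 ring B alkyne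
Product: 10 ring B homologated aldehyde (CH2CHO at C5; C6H2–C7HO), via (E)-alkenyldicyclohexylborane 9 (not isolated)
Conditions: (c-C6H11)2BH, THF, 0 °C → rt; then 30% H2O2, pH 7 phosphate buffer, 0 °C
Reagents that add atoms: dicyclohexylborane, C1CCCCC1BC1CCCCC1 (boron in 9 only); hydrogen peroxide, OO
Why: Anti-Markovnikov hydroboration of the terminal alkyne with a hindered dialkylborane, followed by oxidation of the alkenylborane, should give the aldehyde at C7 and leave C6 as a methylene group.

Step 7
Reactants: 10 ring B homologated aldehyde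
Product: 11 ring B prenyl compound (CH2CH=C(CH3)2 at C5)
Conditions: i-PrPPh3I, n-BuLi, THF, 0 °C; then 10, −78 °C → rt
Reagents that add atoms: isopropyltriphenylphosphonium iodide, CC(C)[P+](c1ccccc1)(c1ccccc1)c1ccccc1.[I-]
Why: Wittig olefination with the non-stabilised isopropylidene ylide should install the trisubstituted C7=C11 alkene, which has no E/Z issue.

Step 8
Reactants: 11 ring B prenyl compound
Product: 12 α-silyloxy aldehyde ((R)-CH(OSiEt3)CHO at C10; C8 is the formyl carbon)
Conditions: (COCl)2, DMSO, CH2Cl2, −78 → −30 °C; then Et3N, −78 → 0 °C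
Reagents that add atoms: none
Why: Under Swern conditions the primary triethylsilyl ether should be cleaved by the chlorosulfonium species and oxidised in situ to the aldehyde, while the secondary triethylsilyl ether at C9 survives (chemoselective Swern oxidation of primary silyl ethers).

Step 9
Reactants: 12 α-silyloxy aldehyde
Product: 13 (4S,5R,7R,8R,9R,10S)-9-(triethylsilyloxy)-2-(triisopropylsilyloxy)eremophila-1,11-dien-8-ol
Conditions: Me2AlCl (1.5 equiv), CH2Cl2, −78 → −40 °C
Reagents that add atoms: none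
Why: The Lewis acid-promoted intramolecular carbonyl-ene reaction (citronellal-to-isopulegol type) should close ring A between C7 and C8 through a chair in which C11, the incipient O8 and the C9 silyloxy group are all equatorial, the alternative chair placing the C9 silyloxy group syn-axial to the C5 methyl group, so that the 7β-isopropenyl group (by hydrogen transfer from a methyl group) and the trans 8α-hydroxyl are set.

Step 10
Reactants: 13 bicyclic alcohol; 14 (R)-2-methylbutanoic acid
Product: 15 8-O-[(2R)-2-methylbutanoyl] ester of 13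
Conditions: DCC, DMAP (cat.), CH2Cl2, 0 °C → rt
Reagents that add atoms: none
Why: Steglich esterification of the unhindered equatorial C8 hydroxyl under cold conditions with catalytic DMAP should proceed without epimerising the α-centre of the acid.

Step 11
Reactants: 15 C8 ester with C9 triethylsilyl ether
Product: 16 (4S,5R,7R,8R,9R,10S)-9-hydroxy compound (C8 ester, C9 β-hydroxyl, silyl enol ether retained)
Conditions: PPTS (cat.), MeOH/CH2Cl2, 0 °C
Reagents that add atoms: none
Why: Mild acid-catalysed methanolysis should remove the secondary triethylsilyl ether, while the far more robust triisopropylsilyl enol ether persists.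

Step 12
Reactants: 16 9β-alcohol
Product: 17 (4S,5R,7R,8R,10S)-9-ketone (C8 ester, silyl enol ether retained)
Conditions: Dess–Martin periodinane, NaHCO3, CH2Cl2, 0 °C → rt
Reagents that add atoms: none
Why: Dess–Martin oxidation under buffered, neutral conditions should give the C9 ketone without epimerising C8 or C10.

Step 13
Reactants: 17 9-ketone
Product: 18 (4S,5R,7R,8R,9S,10S)-9α-alcohol (C8 ester, silyl enol ether retained)
Conditions: LiBH(s-Bu)3, THF, −78 °C; AcOH, −78 °C
Reagents that add atoms: none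
Why: In this bulky trialkylborohydride reduction the hydride should attack C9 from the equatorial β-face, because the axial α-trajectory is blocked by the syn-axial C4 of ring B, giving the axial 9α-alcohol cis to the C8 ester; low temperature and a cold acidic quench suppress acyl migration, and C2 stays masked as the silyl enol ether.

Step 14
Reactants: 18 9α-alcohol; 19 (E)-2-methylbut-2-enoyl chloride
Product: 20 (4S,5R,7R,8R,9S,10S)-8-[(2R)-2-methylbutanoyloxy]-9-[(E)-2-methylbut-2-enoyloxy]-2-(triisopropylsilyloxy)eremophila-1,11-diene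
Conditions: 19 (3 equiv), DMAP, pyridine, CH2Cl2, 0 → 40 °C
Reagents that add atoms: none
Why: DMAP-catalysed acylation with the acid chloride should esterify the axial C9 hydroxyl; the (E)-geometry of the tigloyl unit is the stable one and should be retained.

Step 15
Reactants: 20 diester silyl enol ether
Product: 21 (4S,5R,7R,8R,9S,10S)-8-[(2R)-2-methylbutanoyloxy]-9-[(E)-2-methylbut-2-enoyloxy]eremophil-11-en-2-one (target)
Conditions: Bu4NF, AcOH (1:1), THF, 0 °C
Reagents that add atoms: none
Why: Fluoride-mediated cleavage of the silyl enol ether should release the C2 ketone regiospecifically (no stereocentre is α to C2), and acetic acid buffering protects the two esters.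

Compound list
1 | (R)-but-3-ene-1,2-diol | C=C[C@@H](O)CO | starting material
2 | (R)-3,4-bis(triethylsilyloxy)but-1-ene | C=C[C@@H](O[Si](CC)(CC)CC)CO[Si](CC)(CC)CC | intermediate
3 | but-3-en-2-one | CC(=O)C=C | starting material
4 | (5R,3E)-5,6-bis(triethylsilyloxy)hex-3-en-2-one | CC(=O)/C=C/[C@@H](O[Si](CC)(CC)CC)CO[Si](CC)(CC)CC | intermediate
5 | (5R,3E)-5,6-bis(triethylsilyloxy)-2-(triisopropylsilyloxy)hexa-1,3-diene | C=C(O[Si](C(C)C)(C(C)C)C(C)C)/C=C/[C@@H](O[Si](CC)(CC)CC)CO[Si](CC)(CC)CC | intermediate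
6 | (E)-2-methylbut-2-enal | C/C=C(\C)C=O | starting material
7 | (1R,2S,6S)-2-[(1R)-1,2-bis(triethylsilyloxy)ethyl]-1,6-dimethyl-4-(triisopropylsilyloxy)cyclohex-3-ene-1-carbaldehyde (formyl and side chain cis, the two methyl groups cis) | O=C[C@@]1(C)[C@H](C=C(O[Si](C(C)C)(C(C)C)C(C)C)C[C@@H]1C)[C@@H](O[Si](CC)(CC)CC)CO[Si](CC)(CC)CC | intermediate
8 | ring B alkyne: 7 with ethynyl (C6≡C7H) in place of the formyl group, configuration unchanged | C#C[C@@]1(C)[C@H](C=C(O[Si](C(C)C)(C(C)C)C(C)C)C[C@@H]1C)[C@@H](O[Si](CC)(CC)CC)CO[Si](CC)(CC)CC | intermediate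
9 | (E)-alkenyldicyclohexylborane from 8 (C6H=C7H–B(c-C6H11)2), configuration unchanged | C1CCCCC1B(C1CCCCC1)/C=C/[C@@]2(C)[C@H](C=C(O[Si](C(C)C)(C(C)C)C(C)C)C[C@@H]2C)[C@@H](O[Si](CC)(CC)CC)CO[Si](CC)(CC)CC | intermediate (not isolated)
10 | ring B homologated aldehyde: C5 carries CH2CHO, configuration unchanged | O=CC[C@@]1(C)[C@H](C=C(O[Si](C(C)C)(C(C)C)C(C)C)C[C@@H]1C)[C@@H](O[Si](CC)(CC)CC)CO[Si](CC)(CC)CC | intermediate
11 | ring B prenyl compound: C5 carries CH2CH=C(CH3)2, configuration unchanged | CC(C)=CC[C@@]1(C)[C@H](C=C(O[Si](C(C)C)(C(C)C)C(C)C)C[C@@H]1C)[C@@H](O[Si](CC)(CC)CC)CO[Si](CC)(CC)CC | intermediate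
12 | α-silyloxy aldehyde: C10 carries (R)-CH(OSiEt3)CHO, otherwise as 11 | CC(C)=CC[C@@]1(C)[C@H](C=C(O[Si](C(C)C)(C(C)C)C(C)C)C[C@@H]1C)[C@@H](O[Si](CC)(CC)CC)C=O | intermediate
13 | (4S,5R,7R,8R,9R,10S)-9-(triethylsilyloxy)-2-(triisopropylsilyloxy)eremophila-1,11-dien-8-ol (cis-fused; 7β-isopropenyl, 8α-OH, 9β-OSiEt3) | C=C(C)[C@H]1C[C@@]2(C)[C@H](C=C(O[Si](C(C)C)(C(C)C)C(C)C)C[C@@H]2C)[C@@H](O[Si](CC)(CC)CC)[C@@H]1O | intermediate
14 | (R)-2-methylbutanoic acid | CC[C@@H](C)C(=O)O | starting material
15 | 8-O-[(2R)-2-methylbutanoyl] ester of 13 | C=C(C)[C@H]1C[C@@]2(C)[C@H](C=C(O[Si](C(C)C)(C(C)C)C(C)C)C[C@@H]2C)[C@@H](O[Si](CC)(CC)CC)[C@@H]1OC(=O)[C@H](C)CC | intermediate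
16 | 9β-alcohol: 15 without the triethylsilyl group (9R) | C=C(C)[C@H]1C[C@@]2(C)[C@H](C=C(O[Si](C(C)C)(C(C)C)C(C)C)C[C@@H]2C)[C@@H](O)[C@@H]1OC(=O)[C@H](C)CC | intermediate
17 | 9-ketone (4S,5R,7R,8R,10S) with the C8 ester and the silyl enol ether | C=C(C)[C@H]1C[C@@]2(C)[C@H](C=C(O[Si](C(C)C)(C(C)C)C(C)C)C[C@@H]2C)C(=O)[C@@H]1OC(=O)[C@H](C)CC | intermediate
18 | 9α-alcohol (9S), cis to the C8 ester | C=C(C)[C@H]1C[C@@]2(C)[C@H](C=C(O[Si](C(C)C)(C(C)C)C(C)C)C[C@@H]2C)[C@H](O)[C@@H]1OC(=O)[C@H](C)CC | intermediate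
19 | (E)-2-methylbut-2-enoyl chloride | C/C=C(\C)C(=O)Cl | starting material
20 | (4S,5R,7R,8R,9S,10S)-8-[(2R)-2-methylbutanoyloxy]-9-[(E)-2-methylbut-2-enoyloxy]-2-(triisopropylsilyloxy)eremophila-1,11-diene | C=C(C)[C@H]1C[C@@]2(C)[C@H](C=C(O[Si](C(C)C)(C(C)C)C(C)C)C[C@@H]2C)[C@H](OC(=O)/C(C)=C/C)[C@@H]1OC(=O)[C@H](C)CC | intermediate
21 | (4S,5R,7R,8R,9S,10S)-8-[(2R)-2-methylbutanoyloxy]-9-[(E)-2-methylbut-2-enoyloxy]eremophil-11-en-2-one | C=C(C)[C@H]1C[C@@]2(C)[C@H](CC(=O)C[C@@H]2C)[C@H](OC(=O)/C(C)=C/C)[C@@H]1OC(=O)[C@H](C)CC | target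

Total step count: 15. Longest linear sequence: 15 steps (1 → 21).

Steps most likely to fail

Step 4 (key step). What may go wrong: the silyl dienol ether adds in a Mukaiyama-type 1,2-fashion to the aluminium-activated formyl group instead of undergoing cycloaddition, and π-facial discrimination by the C9 stereocentre is eroded. Fallback, setting out from 5: cycloaddition with (E)-3-methylpent-3-en-2-one (EtAlCl2, CH2Cl2, −78 °C), a ketone dienophile that is far less prone to 1,2-attack and whose acetyl group is a strong endo director, should give the methyl ketone cycloadduct F1. Enolisation on its only enolisable side (LiN(i-Pr)2, THF, −78 °C) and O-phosphorylation with ClP(O)(OEt)2 should give the enol diethyl phosphate F2. Elimination with further LiN(i-Pr)2 (−78 → 0 °C, then water) should deliver alkyne 8, where the route is rejoined; step 5 is then not needed.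

Step 9. What may go wrong: ring closure through the alternative chair, or stepwise cationic pathways (chloride capture, loss of silyl groups), giving the wrong C7/C8 configuration or no isopropenyl group. Fallback, setting out from 7: Wittig reaction with Ph3P=CHC(O)CH3 (toluene, 90 °C) should give the (E)-enone F3, and Swern oxidation as in step 8 the keto aldehyde F4. Reductive aldol cyclisation with [(Ph3P)CuH]6 (toluene, −40 °C → rt), followed by base equilibration at C7 (cat. DBU), should give the all-equatorial β-hydroxy ketone F5 under thermodynamic rather than kinetic control. Methylenation of the acetyl group (Zn, CH2Br2, TiCl4, THF) returns to 13.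

Step 14. What may go wrong: under the basic acylation conditions the 2-methylbutanoyl group migrates from O8 to the neighbouring cis hydroxyl at C9 faster than the hindered axial hydroxyl is acylated, so that the two ester positions are scrambled. Fallback, setting out from 13, with the hindered acylation done before any neighbouring ester exists:
- silylation of the C8 hydroxyl (t-BuMe2SiOTf, 2,6-lutidine) gives the bis-silyl ether F6;
- selective methanolysis of the triethylsilyl ether (PPTS, MeOH) gives the 9β-alcohol F7;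
- Dess–Martin oxidation gives the ketone F8;
- LiBH(s-Bu)3 at −78 °C gives the 9α-alcohol F9;
- acylation with 19 (DMAP, pyridine) gives the tiglate F10;
- HF·pyridine removes both remaining silyl groups to give the keto alcohol F11;
- Steglich esterification of the unhindered equatorial C8 hydroxyl with 14 (DCC, DMAP) gives 21 directly.

Further compounds
F1 | step 4 | methyl ketone cycloadduct (acetyl at C5 in place of the formyl group of 7) | CC(=O)[C@@]1(C)[C@H](C=C(O[Si](C(C)C)(C(C)C)C(C)C)C[C@@H]1C)[C@@H](O[Si](CC)(CC)CC)CO[Si](CC)(CC)CC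
F2 | step 4 | enol diethyl phosphate of F1 | C=C(OP(=O)(OCC)OCC)[C@@]1(C)[C@H](C=C(O[Si](C(C)C)(C(C)C)C(C)C)C[C@@H]1C)[C@@H](O[Si](CC)(CC)CC)CO[Si](CC)(CC)CC
F3 | step 9 | (E)-enone from 7 (C5 carries CH=CH–C(O)CH3) | CC(=O)/C=C/[C@@]1(C)[C@H](C=C(O[Si](C(C)C)(C(C)C)C(C)C)C[C@@H]1C)[C@@H](O[Si](CC)(CC)CC)CO[Si](CC)(CC)CC
F4 | step 9 | keto aldehyde (enone at C5, (R)-CH(OSiEt3)CHO at C10) | CC(=O)/C=C/[C@@]1(C)[C@H](C=C(O[Si](C(C)C)(C(C)C)C(C)C)C[C@@H]1C)[C@@H](O[Si](CC)(CC)CC)C=O
F5 | step 9 | β-hydroxy ketone (7β-acetyl, 8α-hydroxyl, 9β-triethylsilyloxy, cis-fused) | CC(=O)[C@H]1C[C@@]2(C)[C@H](C=C(O[Si](C(C)C)(C(C)C)C(C)C)C[C@@H]2C)[C@@H](O[Si](CC)(CC)CC)[C@@H]1O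
F6 | step 14 | 8-O-tert-butyldimethylsilyl ether of 13 | C=C(C)[C@H]1C[C@@]2(C)[C@H](C=C(O[Si](C(C)C)(C(C)C)C(C)C)C[C@@H]2C)[C@@H](O[Si](CC)(CC)CC)[C@@H]1O[Si](C)(C)C(C)(C)C
F7 | step 14 | 9β-alcohol with 8-O-tert-butyldimethylsilyl ether | C=C(C)[C@H]1C[C@@]2(C)[C@H](C=C(O[Si](C(C)C)(C(C)C)C(C)C)C[C@@H]2C)[C@@H](O)[C@@H]1O[Si](C)(C)C(C)(C)C
F8 | step 14 | 9-ketone with 8-O-tert-butyldimethylsilyl ether | C=C(C)[C@H]1C[C@@]2(C)[C@H](C=C(O[Si](C(C)C)(C(C)C)C(C)C)C[C@@H]2C)C(=O)[C@@H]1O[Si](C)(C)C(C)(C)C
F9 | step 14 | 9α-alcohol with 8-O-tert-butyldimethylsilyl ether | C=C(C)[C@H]1C[C@@]2(C)[C@H](C=C(O[Si](C(C)C)(C(C)C)C(C)C)C[C@@H]2C)[C@H](O)[C@@H]1O[Si](C)(C)C(C)(C)C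
F10 | step 14 | 9α-tiglate with 8-O-tert-butyldimethylsilyl ether | C=C(C)[C@H]1C[C@@]2(C)[C@H](C=C(O[Si](C(C)C)(C(C)C)C(C)C)C[C@@H]2C)[C@H](OC(=O)/C(C)=C/C)[C@@H]1O[Si](C)(C)C(C)(C)C
F11 | step 14 | keto alcohol (C2 ketone, 8α-hydroxyl, 9α-tiglate) | C=C(C)[C@H]1C[C@@]2(C)[C@H](CC(=O)C[C@@H]2C)[C@H](OC(=O)/C(C)=C/C)[C@@H]1O
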